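In the fresh mixture the ring closure was the slow road: it took 0.30 /h of the substrate present, against 1.08 /h for the dimer step.

    substrate ⇌ ring (K1 = 3.1, k1 = 0.30 /h)
    substrate + open dimer → open trimer (k2 = 1.2 /M/h)
    2 substrate → open dimer (k3 = 2.7 /M/h)

- autumn: substrate 0.20 M; time 5.0 h; everything together in a closed stirred flask, run for 5.0 h
- dawn: substrate 0.20 M; one stirred flow tank at steady state, fed with the mixture as stated, mean residence time 5.0 h

- percentages count the substrate that a species holds: one open dimer counts as two
- percentages count the substrate that a species holds: one open trimer counts as three
- two of one species on the left: rate k times its square, two consumed each time
- the stated concentrations are those of everything mixed, before any reaction; amounts are the same in each set-up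
- run time (autumn): 5.0 h

1. the set-up with the highest share of ring in all that became ring or open dimer or open trimer, at the outlet or at the end ("none" if the first two lie within 2 percentage points) (autumn / dawn / none)
2. share of ring in all that became ring or open dimer or open trimer, at the outlet or at the end, autumn
3. share of ring in all that became ring or open dimer or open trimer, at the outlet or at the end, dawn

I wrote s for the substrate as a fraction of the charge. Ring closure draws in proportion to s and the dimer step in proportion to its square, so I divided the first figure above by the second. That gave the crossover fraction f, the s at which the two forward draws are equal: 0.278. At any moment ring takes f/(f+s) of the two draws, the instantaneous selectivity.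

I set the open trimer aside in both reckonings. In the tank dawn, ring reopens before it leaves, which raises the ratio of dimer to ring at the outlet from s/f by a factor 1.48. The substrate balance is then a quadratic, with root s = 0.283, and so ring's share came to 39.8 %.

In the flask autumn, with ring's return ignored at this stage, the two forward draws integrate in closed form and put s at 0.0588 by my estimate. Summing the selectivity down to there gave the ring made. I let that ring reopen for half the run on average, a factor 0.785, and ring's share came to 30.9 %. My choice was therefore dawn.

The forecast, reached by another route, also named dawn, with 30.1 % for autumn and 37.9 % for dawn, both lower than mine . Its ground was this: “The tank keeps substrate low, which favours the first-order ring closure over the second-order steps”.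

The simulation gave 30.5 % for autumn and 37.9 % for dawn, so dawn stood highest.

In autumn, the dimer step used substrate at 2.2 times the forward rate of ring closure at 0.438 h, but at 0.32 times that rate at 5.00 h, where the substrate left, 8.96 %, stood below f and gives s/f = 0.322. In the neighbouring flask charged with 0.050 M, f is 1.11, above the whole charge, and that flask ended with ring at 47.6 % against open dimer at 28.1 %, a ring share of 60.1 %.

The numbers of this flask belong to no real substance; what happens was integrated by code.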